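## Analysis of the target

Locants used throughout: C1(OH)–C2(CH3)=C3–C4–C5 is the chain on C6; the core is C6, O7, C8, C9, C10, C11, C12(OH), O13, C14(=O); C15–C16–C17(CH3)=C18–C19(OH) is the chain on C8.

The core of target 36 is a 6,8-dioxabicyclo[3.2.2]nonan-7-one. The bridgeheads C6 and C9 are joined by an ether bridge (O7–C8), a lactone bridge (C14–O13) and a carbon bridge (C12–C11–C10). This gives a 1,4-dioxan-2-one (ring A), an oxepane and a seven-membered lactone ring that share the bridgeheads.

There are four stereocentres: C6 (R, quaternary), C8 (S), C9 (R, quaternary, methyl-bearing) and C12 (S, secondary carbinol). On ring A the bonds C6–C12, C9–C10 and C8–C15 lie on one face and C6–C5 and the C9 methyl on the other; the C12 hydroxyl points towards the lactone bridge. Both chains end in (Z)-trisubstituted allylic alcohols.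

Sensitive features are:
- the β-hydroxy lactone (retro-aldol from a C12 alkoxide);
- the tertiary-alkyl C9–O13 ester bond (ionisable under acid, especially while C9 is still allylic);
- the allylic alcohols;
- any hydroxyl placed on C4, which would be γ to C14 and would exchange the strained bridged lactone for a spiro γ-butyrolactone.

The difficulty lies in two fully substituted, oxygen-bearing bridgeheads in a 1,4-relationship, the strain of the bridge, and two nearly identical side chains that must be told apart. The strategy rests on the C10–C11 segment of the carbon bridge: it is an unsubstituted CH2–CH2 link between the quaternary C9 and the carbinol C12. It can therefore come from a C10=C11 alkene made by joining two vinyl groups that sit on a finished ring A.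

## Retrosynthetic reasoning

**36 from 35.** Only three O–Si bonds are cut. All three hydroxyls are carried as silyl ethers so that one acidic fluoride treatment ends the synthesis without ever forming a C12 alkoxide.

**35 and 27 from the core.** The bonds C4–C3 and C16–C17 are cut; each is the sp3–sp2 bond next to a trisubstituted alkene. This places the Z geometry in the small vinyl iodides 33 and 25, which come stereospecifically from alkynols 29 and 22. It also leaves the core with two saturated two-carbon stubs, which the metathesis requires, since a trisubstituted alkene in either chain could close a cyclohexene with a vinyl group. The forward reactions are Negishi couplings of organozincs 34 and 26, which tolerate the lactone.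

The two couplings must be done in turn. The C16 stub is a benzyl ether that is freed in the same operation that saturates C10=C11 (19 to 20) and is then converted into iodide 21. The C4 stub is carried as a chloride from the moment it is introduced (16) and is exchanged for iodide only after the first coupling (27 to 28). A hydroxyl is never placed on C4, because of the lactone interchange noted above.

**20 from 19, and 19 from 18 (key disconnection).** After adding back the C10=C11 unsaturation, that bond is cut. It is the only core bond flanked by two substituent-free carbons, and cutting it leaves ring A with all four stereocentres already in place, so the ring closure creates none. Cutting C6–C12, O13–C9 or O7–C8 instead would make a ring and a stereocentre in the same event. The forward reaction is a ring-closing metathesis of diene 18, which must win over intermolecular metathesis and needs both vinyl groups on one face of ring A.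

**18 from 14 and 16.** The C6–C5 bond is cut (enolate alkylation). The order of the two bond formations at C6 is dictated by the template: whatever reaches the enolate carbon last enters trans to the C8 chain and trans to the C9 vinyl group. The arm that has to bridge must be cis to that vinyl group, so the carbinol arm is attached first and the stub last. In the reverse order the aldol would place the arm on the wrong face and the diene could not close.

**14 from 13, and 13 from 10 and 11.** The C6–C12 bond is cut (aldol with acrolein 11 through boron enolate 12). This step sets C12; the C6 configuration it makes is provisional and is overwritten in the alkylation.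

**10 from 9, and 9 from 7 and 8.** The ester bond O13–C14 and the ether bond O7–C6 are cut, which removes the glycolate unit (bromoacetic acid 8) from diol 7.

**7 from 4 and 5; 4 from 3; 3 from 1 and 2.** The terminal vinyl carbon is removed, leading back to terminal epoxide 4 and sulfonium salt 5. Epoxy alcohol 4 holds C8 and C9 in the erythro relationship that a Sharpless kinetic resolution of racemic allylic alcohol 3 delivers directly. The more obvious route through a trisubstituted (E)-allylic alcohol would need an oxygen nucleophile to invert C8 with uncertain regiochemistry. Alcohol 3 is one Grignard addition from 1 and 2.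

## Alternatives that were turned down

**Alternative 1:** The lactone bond O13–C9 is cut, with the oxepane already in place. In the forward step iodine activates the exocyclic C9 methylene of oxepane acid A1, and the C14 carboxylate on C6 captures C9 across the seven-membered ring to give iodomethyl lactone A2.
- For: the lactone ring and the C9 stereocentre arise in one event whose facial sense is fixed by the tether, and attack at the more substituted carbon is the normal regiochemistry. Both side chains are complete, so A2 is two operations from the target, which is fewer end-game steps than the chosen plan.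
- Against: A1 carries two trisubstituted alkenes that are more nucleophilic than the 1,1-disubstituted one and compete for the iodonium ion. The iodide of A2 is neopentyl-like and can only be removed through a radical; that β-acyloxyalkyl radical is set up for a 1,2-acyloxy shift to the tertiary radical (lactone enlargement) and for cyclisation onto the C17 alkene. The real difficulty moves into building A1, an oxepane with a quaternary C6, defined C8 and C12 and an exocyclic alkene.
- Comparison: the chosen plan spends more steps after its key event, but it keeps every alkene other than the two reacting vinyl groups out of the molecule until the core exists, and it ends the core with a hydrogenation instead of a radical reduction.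

**Alternative 2:** The ether bond O7–C8 and the C8–H bond are cut; the oxepane is reached through a bicyclic ketal. Acid converts keto diol A3 into ketal A4. i-Bu2AlH bound to the C12 oxygen then cleaves the C8–O(C12) bond and delivers hydride to C8 from the same side, giving oxepane A5.
- For: ketalisation is thermodynamically driven and makes the seven-membered ring without a medium-ring cyclisation, and the internal hydride delivery ties C8 to C12. As a way of making the oxepane it is stronger than anything in the chosen plan.
- Against: A5 has no lactone. C14 is still a protected primary alcohol, so deprotection, two oxidations, removal of the silyl group from the tertiary C9 oxygen and a lactonisation across the ring remain, all in the presence of two allylic silyl ethers. Which ketal C–O bond breaks depends on which oxygen the aluminium binds, and the other cleavage gives a tetrahydropyran. A3 needs three stereocentres (C6, C9, C12) made one at a time in an open chain.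
- Comparison: the chosen plan takes C6 and C12 from the ring template of 10 and reaches the complete bicycle in one closure.

**Alternative 3:** The C6–C12 bond is cut and closed last, intramolecularly. SmI2 reduces the C6–Br bond of bromo lactone aldehyde A6, and the samarium enolate adds to the tethered C12 aldehyde to give bis-silyl ether A7.
- For: it is the most convergent of the four. Both chains are present, A7 is one deprotection from the target, and the reagent spares alkenes and silyl ethers. The enolate can reach the aldehyde from one face only, so C6 follows from geometry. On step count after the key step it is clearly stronger.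
- Against: A6 carries bromine and an ether oxygen on the same carbon, an α-halo ether that ionises and hydrolyses easily, and it must be made by enolate bromination in a molecule that also carries or later reveals an aldehyde. C12, the stereocentre hardest to correct afterwards, would be created in the same step that builds the strained bridge, with its sense depending on chelated versus open transition states. The aldol closure is reversible, so the strained aldolate can revert.
- Comparison: the chosen plan sets C12 and C6 on the unstrained monocycle through reactions with established transition-state models, and uses an irreversible, stereochemically silent reaction for the strained closure.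

Key step: step 10

Remark: 3-(benzyloxy)propanal 1 is taken as a purchased compound; the unreacted (R)-enantiomer of 3 left by step 2 is removed by chromatography and not carried on.

Step 1
Reactants: 1 3-(benzyloxy)propanal; 2 isopropenylmagnesium bromide
Product: 3 (±)-5-(benzyloxy)-2-methylpent-1-en-3-ol
Conditions: THF, −78 → 0 °C; aq. NH4Cl
Reagents that add atoms: none
Why: Grignard 1,2-addition of an alkenylmagnesium halide to an aliphatic aldehyde; at −78 °C addition should outrun β-elimination of benzyl alcohol. The carbinol is made racemic on purpose, because step 2 resolves it.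

Step 2
Reactants: 3 (±)-5-(benzyloxy)-2-methylpent-1-en-3-ol
Product: 4 (1S)-3-(benzyloxy)-1-[(2R)-2-methyloxiran-2-yl]propan-1-ol
Conditions: Ti(OiPr)4 (cat.), L-(+)-diisopropyl tartrate, t-BuOOH (0.45 equiv), 4 Å MS, CH2Cl2, −20 °C
Reagents that add atoms: tert-butyl hydroperoxide, CC(C)(C)OO
Why: Sharpless kinetic resolution: with the L-(+)-tartrate the (S)-enantiomer of a secondary allylic alcohol (OH > alkenyl > alkyl > H) is epoxidised much faster than the (R)-enantiomer and gives the erythro epoxy alcohol, so C8 (S) and C9 (R) are set together. Holding conversion just under one half should keep the product highly enriched; 2-substituted 1-alken-3-ols are among the best substrates for this resolution.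

Step 3
Reactants: 4 (1S)-3-(benzyloxy)-1-[(2R)-2-methyloxiran-2-yl]propan-1-ol; 5 trimethylsulfonium iodide
Product: 7 (3R,4S)-6-(benzyloxy)-3-methylhex-1-ene-3,4-diol, via sulfonium betaine 6 (not isolated)
Conditions: 5 (4 equiv), n-BuLi (4 equiv), THF, −10 °C; then 4, −10 → 23 °C
Reagents that add atoms: none
Why: One-carbon homologation of a terminal epoxide to an allylic alcohol with dimethylsulfonium methylide: the ylide opens the epoxide at its unsubstituted CH2 (C10), and a second equivalent eliminates dimethyl sulfide from the betaine to give the vinyl group. No bond to C9 is touched, so the tertiary carbinol keeps its configuration; the free secondary hydroxyl only consumes one more equivalent of base.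

Step 4
Reactants: 7 (3R,4S)-6-(benzyloxy)-3-methylhex-1-ene-3,4-diol; 8 bromoacetic acid
Product: 9 2-{[(3S,4R)-1-(benzyloxy)-4-hydroxy-4-methylhex-5-en-3-yl]oxy}acetic acid
Conditions: NaH (3 equiv), THF, 0 → 50 °C; then cold dilute citric acid
Reagents that add atoms: none
Why: Williamson etherification with sodium bromoacetate; the secondary C8 alkoxide is far less hindered than the tertiary allylic C9 alkoxide, and the carboxylate (unlike an ester) cannot transfer its acyl group to either oxygen.

Step 5
Reactants: 9 2-{[(3S,4R)-1-(benzyloxy)-4-hydroxy-4-methylhex-5-en-3-yl]oxy}acetic acid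
Product: 10 (5S,6R)-5-[2-(benzyloxy)ethyl]-6-ethenyl-6-methyl-1,4-dioxan-2-one
Conditions: EDC·HCl, DMAP, CH2Cl2, 0 → 23 °C
Reagents that add atoms: none
Why: Carbodiimide (Steglich-type) lactonisation of a δ-hydroxy acid to the six-membered ring, helped by the fully substituted carbinol carbon. The neutral conditions avoid ionising the tertiary allylic C9–O bond, which an acid-driven lactonisation would risk.

Step 6
Reactants: 10 (5S,6R)-5-[2-(benzyloxy)ethyl]-6-ethenyl-6-methyl-1,4-dioxan-2-one; 11 acrolein
Product: 13 (3S,5S,6R)-5-[2-(benzyloxy)ethyl]-6-ethenyl-3-[(1S)-1-hydroxyprop-2-en-1-yl]-6-methyl-1,4-dioxan-2-one, via dicyclohexylboron enolate 12 (not isolated)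
Conditions: Cy2BOTf, Et3N, CH2Cl2, −78 °C; 11, −78 °C; pH 7 buffer, MeOH, H2O2, 0 °C
Reagents that add atoms: none
Why: Boron-mediated anti glycolate aldol of a 1,4-dioxan-2-one: the ring fixes the enolate geometry, the closed Zimmerman–Traxler chair with the aldehyde vinyl group equatorial gives the anti adduct, and the aldehyde meets the enolate face opposite the C8 chain and the axial C9 vinyl group; together these should set C12 as S. The C6 configuration made here is provisional (replaced in step 9); at −78 °C the boron enolate of this allylic ester should not undergo Ireland–Claisen ring contraction.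

Step 7
Reactants: 13 (3S,5S,6R)-5-[2-(benzyloxy)ethyl]-6-ethenyl-3-[(1S)-1-hydroxyprop-2-en-1-yl]-6-methyl-1,4-dioxan-2-one
Product: 14 (3S,5S,6R)-5-[2-(benzyloxy)ethyl]-3-[(1S)-1-{[tert-butyl(dimethyl)silyl]oxy}prop-2-en-1-yl]-6-ethenyl-6-methyl-1,4-dioxan-2-one
Conditions: TBSOTf, 2,6-lutidine, CH2Cl2, −78 → 0 °C
Reagents that add atoms: tert-butyldimethylsilyl trifluoromethanesulfonate, CC(C)(C)[Si](C)(C)OS(=O)(=O)C(F)(F)F
Why: Silylation of a hindered secondary alcohol with a silyl triflate and a hindered pyridine; no alkoxide is formed, so retro-aldol cleavage is avoided.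

Step 8
Reactants: 15 2-chloroethanol
Product: 16 2-chloroethyl trifluoromethanesulfonate
Conditions: Tf2O, 2,6-lutidine, CH2Cl2, −78 → −20 °C; used at once
Reagents that add atoms: trifluoromethanesulfonic anhydride, O=S(=O)(OS(=O)(=O)C(F)(F)F)C(F)(F)F
Why: Triflation of a primary alcohol; the triflate is displaced orders of magnitude faster than the chloride, so 16 alkylates only through the carbon bearing the triflate and delivers the stub at the halide level.

Step 9
Reactants: 14 (3S,5S,6R)-5-[2-(benzyloxy)ethyl]-3-[(1S)-1-{[tert-butyl(dimethyl)silyl]oxy}prop-2-en-1-yl]-6-ethenyl-6-methyl-1,4-dioxan-2-one; 16 2-chloroethyl trifluoromethanesulfonate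
Product: 18 (3R,5S,6R)-5-[2-(benzyloxy)ethyl]-3-[(1S)-1-{[tert-butyl(dimethyl)silyl]oxy}prop-2-en-1-yl]-3-(2-chloroethyl)-6-ethenyl-6-methyl-1,4-dioxan-2-one, via lithium enolate 17 (not isolated)
Conditions: LiN(iPr)2, THF, −78 °C; 16, DMPU, −78 → −50 °C
Reagents that add atoms: none
Why: Alkylation of a lactone lithium enolate with a primary triflate to form the quaternary C6. The electrophile should add axially to the half-chair enolate on the face anti to the equatorial C8 chain and the axial C9 vinyl group, which pushes the silyloxyallyl arm onto the vinyl face (6R); the rotamer of the exocyclic carbinol carbon that minimises allylic strain holds its silyloxy group on the far face and reinforces this. The low temperature and the reactive triflate keep loss of silanolate and [3,3] rearrangement of the allyl ester enolate from competing.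

Step 10
Reactants: 18 (3R,5S,6R)-5-[2-(benzyloxy)ethyl]-3-[(1S)-1-{[tert-butyl(dimethyl)silyl]oxy}prop-2-en-1-yl]-3-(2-chloroethyl)-6-ethenyl-6-methyl-1,4-dioxan-2-one
Product: 19 (1R,2S,5R,9S)-9-[2-(benzyloxy)ethyl]-2-{[tert-butyl(dimethyl)silyl]oxy}-1-(2-chloroethyl)-5-methyl-6,8-dioxabicyclo[3.2.2]non-3-en-7-one
Conditions: second-generation Grubbs catalyst RuCl2(=CHPh)(PCy3)(H2IMes) (10 mol %), toluene (0.002 M), 80 °C, argon purge
Reagents that add atoms: none
Why: Ring-closing olefin metathesis: the ruthenium benzylidene exchanges with one vinyl group, the resulting alkylidene adds [2+2] to the other, and cycloreversion of the ruthenacyclobutane releases ethene and leaves the C10=C11 bond. The closest known reaction type is ring-closing metathesis of cis-1,4-dialkenyl six-membered rings to bridged bicycles. One new bond closes two rings at once, the oxepane (C6–O7–C8–C9–C10–C11–C12) and the seven-membered lactone ring (C6–C14–O13–C9–C10–C11–C12), both by bridging the 1,4-positions of ring A across its boat, which the planar ester unit already favours. No stereocentre is formed, and the cis geometry of C10=C11 is enforced by the seven-membered rings. The step needs closure to beat cross-metathesis and needs both vinyl groups on one face of ring A; the 6R configuration from step 9 puts them in the two flagpole positions (methyl and chloroethyl take the bowsprit positions), and high dilution with removal of ethene should make closure the only productive and irreversible path. Chemoselectivity is secured by the substrate, which has no third alkene because both chains are saturated stubs. Both alkenes adjoin fully substituted or silyloxy-bearing carbons, so loading is slow; hence the N-heterocyclic-carbene catalyst and 80 °C.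

Step 11
Reactants: 19 (1R,2S,5R,9S)-9-[2-(benzyloxy)ethyl]-2-{[tert-butyl(dimethyl)silyl]oxy}-1-(2-chloroethyl)-5-methyl-6,8-dioxabicyclo[3.2.2]non-3-en-7-one
Product: 20 (1R,2S,5R,9S)-2-{[tert-butyl(dimethyl)silyl]oxy}-1-(2-chloroethyl)-9-(2-hydroxyethyl)-5-methyl-6,8-dioxabicyclo[3.2.2]nonan-7-one
Conditions: H2 (1 atm), Pd(OH)2/C, EtOAc, 23 °C
Reagents that add atoms: none
Why: Heterogeneous hydrogenation of the cis-disubstituted bridge alkene together with hydrogenolysis of the benzyl ether; primary alkyl chloride, silyl ether and lactone are inert in ethyl acetate. The allylic C9–O13 bond is at a bridgehead, where an allyl–palladium species cannot become planar, so allylic hydrogenolysis is not expected.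

Step 12
Reactants: 20 (1R,2S,5R,9S)-2-{[tert-butyl(dimethyl)silyl]oxy}-1-(2-chloroethyl)-9-(2-hydroxyethyl)-5-methyl-6,8-dioxabicyclo[3.2.2]nonan-7-one
Product: 21 (1R,2S,5R,9S)-2-{[tert-butyl(dimethyl)silyl]oxy}-1-(2-chloroethyl)-9-(2-iodoethyl)-5-methyl-6,8-dioxabicyclo[3.2.2]nonan-7-one
Conditions: I2, PPh3, imidazole, CH2Cl2, 0 → 23 °C
Reagents that add atoms: iodine, II
Why: Appel-type iodination of a primary alcohol (SN2 on the alkoxyphosphonium ion); this hydroxyl is too far from C14 to exchange with the lactone, and the chloride and silyl ether are untouched.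

Step 13
Reactants: 22 but-2-yn-1-ol
Product: 24 (2Z)-3-iodobut-2-en-1-ol, via cyclic alkenylaluminate 23 (not isolated)
Conditions: NaAlH2(OCH2CH2OMe)2, THF, 0 → 23 °C; I2, THF, −78 → 0 °C
Reagents that add atoms: iodine, II
Why: trans-Hydroalumination of a propargylic alcohol: the alkoxide-bound aluminium hydride delivers hydride to C2 and aluminium to C3 within a five-membered aluminate, and iodinolysis with retention places iodine cis to CH2OH (Z).

Step 14
Reactants: 24 (2Z)-3-iodobut-2-en-1-ol
Product: 25 tert-butyl{[(2Z)-3-iodobut-2-en-1-yl]oxy}dimethylsilane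
Conditions: TBSCl, imidazole, CH2Cl2, 23 °C
Reagents that add atoms: tert-butyldimethylsilyl chloride, CC(C)(C)[Si](C)(C)Cl
Why: Standard silylation of a primary allylic alcohol; the hydroxyl is masked so that it cannot protonate the organozinc in step 15.

Step 15
Reactants: 21 (1R,2S,5R,9S)-2-{[tert-butyl(dimethyl)silyl]oxy}-1-(2-chloroethyl)-9-(2-iodoethyl)-5-methyl-6,8-dioxabicyclo[3.2.2]nonan-7-one; 25 tert-butyl{[(2Z)-3-iodobut-2-en-1-yl]oxy}dimethylsilane
Product: 27 (1R,2S,5R,9S)-2-{[tert-butyl(dimethyl)silyl]oxy}-9-[(3Z)-5-{[tert-butyl(dimethyl)silyl]oxy}-3-methylpent-3-en-1-yl]-1-(2-chloroethyl)-5-methyl-6,8-dioxabicyclo[3.2.2]nonan-7-one, via alkylzinc iodide 26 (not isolated)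
Conditions: Zn dust (activated with BrCH2CH2Br, Me3SiCl), DMF, 35 °C; then 25, Pd(PPh3)4 (5 mol %), THF–DMF, 23 → 45 °C
Reagents that add atoms: none
Why: Negishi coupling: zinc inserts into the primary C–I bond but not the C–Cl bond and the organozinc tolerates the lactone; the zerovalent palladium catalyst couples it with the vinyl iodide with retention of the Z geometry. Primary alkylzinc reagents transmetallate and reductively eliminate faster than β-hydride elimination under these conditions.

Step 16
Reactants: 27 (1R,2S,5R,9S)-2-{[tert-butyl(dimethyl)silyl]oxy}-9-[(3Z)-5-{[tert-butyl(dimethyl)silyl]oxy}-3-methylpent-3-en-1-yl]-1-(2-chloroethyl)-5-methyl-6,8-dioxabicyclo[3.2.2]nonan-7-one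
Product: 28 (1R,2S,5R,9S)-2-{[tert-butyl(dimethyl)silyl]oxy}-9-[(3Z)-5-{[tert-butyl(dimethyl)silyl]oxy}-3-methylpent-3-en-1-yl]-1-(2-iodoethyl)-5-methyl-6,8-dioxabicyclo[3.2.2]nonan-7-one
Conditions: NaI, NaHCO3, butan-2-one, 70 °C
Reagents that add atoms: sodium iodide, [Na+].[I-]
Why: Finkelstein halide exchange, an SN2 reaction at a primary carbon two bonds from the quaternary centre, driven by precipitation of sodium chloride. The C4 handle thereby reaches the iodide without ever passing through the alcohol.

Step 17
Reactants: 29 prop-2-yn-1-ol; 30 methylmagnesium bromide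
Product: 32 (2Z)-3-iodo-2-methylprop-2-en-1-ol, via alkenylmagnesium alkoxide 31 (not isolated)
Conditions: 30 (2.5 equiv), CuI (10 mol %), THF, −20 → 23 °C; I2, −78 → 0 °C
Reagents that add atoms: iodine, II
Why: Copper-catalysed anti-carbomagnesiation of propargyl alcohol: methyl adds to C2 and magnesium to C3, held cis to the alkoxide by chelation; iodinolysis with retention gives the Z iodide.

Step 18
Reactants: 32 (2Z)-3-iodo-2-methylprop-2-en-1-ol
Product: 33 tert-butyl{[(2Z)-3-iodo-2-methylprop-2-en-1-yl]oxy}dimethylsilane
Conditions: TBSCl, imidazole, CH2Cl2, 23 °C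
Reagents that add atoms: tert-butyldimethylsilyl chloride, CC(C)(C)[Si](C)(C)Cl
Why: Standard silylation of a primary allylic alcohol, for the same reason as in step 14.

Step 19
Reactants: 28 (1R,2S,5R,9S)-2-{[tert-butyl(dimethyl)silyl]oxy}-9-[(3Z)-5-{[tert-butyl(dimethyl)silyl]oxy}-3-methylpent-3-en-1-yl]-1-(2-iodoethyl)-5-methyl-6,8-dioxabicyclo[3.2.2]nonan-7-one; 33 tert-butyl{[(2Z)-3-iodo-2-methylprop-2-en-1-yl]oxy}dimethylsilane
Product: 35 (1R,2S,5R,9S)-2-{[tert-butyl(dimethyl)silyl]oxy}-1-[(3Z)-5-{[tert-butyl(dimethyl)silyl]oxy}-4-methylpent-3-en-1-yl]-9-[(3Z)-5-{[tert-butyl(dimethyl)silyl]oxy}-3-methylpent-3-en-1-yl]-5-methyl-6,8-dioxabicyclo[3.2.2]nonan-7-one, via alkylzinc iodide 34 (not isolated)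
Conditions: Zn dust (activated with BrCH2CH2Br, Me3SiCl), DMF, 30 °C; then 33, Pd(PPh3)4 (5 mol %), THF–DMF, 23 → 40 °C
Reagents that add atoms: none
Why: Second Negishi coupling, with an unhindered terminal vinyl iodide; organozinc reagents that sit γ to a tertiary-alkyl ester are known to form and couple without attacking the ester. The Z geometry of 33 is carried over unchanged.

Step 20
Reactants: 35 (1R,2S,5R,9S)-2-{[tert-butyl(dimethyl)silyl]oxy}-1-[(3Z)-5-{[tert-butyl(dimethyl)silyl]oxy}-4-methylpent-3-en-1-yl]-9-[(3Z)-5-{[tert-butyl(dimethyl)silyl]oxy}-3-methylpent-3-en-1-yl]-5-methyl-6,8-dioxabicyclo[3.2.2]nonan-7-one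
Product: 36 (1R,2S,5R,9S)-2-hydroxy-1-[(3Z)-5-hydroxy-4-methylpent-3-en-1-yl]-9-[(3Z)-5-hydroxy-3-methylpent-3-en-1-yl]-5-methyl-6,8-dioxabicyclo[3.2.2]nonan-7-one
Conditions: HF·pyridine, pyridine, THF, 0 → 23 °C
Reagents that add atoms: none
Why: Global desilylation with buffered acidic fluoride; no C12 alkoxide is formed, so the β-hydroxy lactone cannot undergo retro-aldol opening, and the conditions are mild enough for the allylic alcohols and the tertiary-alkyl ester.

## Compound list

1 | 3-(benzyloxy)propanal | O=CCCOCc1ccccc1 | starting material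
2 | isopropenylmagnesium bromide | CC(=C)[Mg]Br | starting material
3 | (±)-5-(benzyloxy)-2-methylpent-1-en-3-ol | CC(=C)C(O)CCOCc1ccccc1 | intermediate
4 | (1S)-3-(benzyloxy)-1-[(2R)-2-methyloxiran-2-yl]propan-1-ol | C[C@@]1(CO1)[C@@H](O)CCOCc1ccccc1 | intermediate
5 | trimethylsulfonium iodide | C[S+](C)C.[I-] | starting material
6 | sulfonium betaine from ylide opening of 4 at C10 (lithium alkoxide at C8, oxide at C9) | C[S+](C)CC[C@@](C)([O-])[C@@H](O[Li])CCOCc1ccccc1 | intermediate (not isolated)
7 | (3R,4S)-6-(benzyloxy)-3-methylhex-1-ene-3,4-diol | C=C[C@@](C)(O)[C@@H](O)CCOCc1ccccc1 | intermediate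
8 | bromoacetic acid | OC(=O)CBr | starting material
9 | 2-{[(3S,4R)-1-(benzyloxy)-4-hydroxy-4-methylhex-5-en-3-yl]oxy}acetic acid | OC(=O)CO[C@@H](CCOCc1ccccc1)[C@](C)(O)C=C | intermediate
10 | (5S,6R)-5-[2-(benzyloxy)ethyl]-6-ethenyl-6-methyl-1,4-dioxan-2-one | O=C1CO[C@@H](CCOCc2ccccc2)[C@@](C)(C=C)O1 | intermediate
11 | acrolein (prop-2-enal) | C=CC=O | starting material
12 | dicyclohexylboron enolate of 10 | C1CCCCC1B(C1CCCCC1)OC1=CO[C@@H](CCOCc2ccccc2)[C@@](C)(C=C)O1 | intermediate (not isolated)
13 | (3S,5S,6R)-5-[2-(benzyloxy)ethyl]-6-ethenyl-3-[(1S)-1-hydroxyprop-2-en-1-yl]-6-methyl-1,4-dioxan-2-one | C=C[C@H](O)[C@@H]1O[C@@H](CCOCc2ccccc2)[C@@](C)(C=C)OC1=O | intermediate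
14 | (3S,5S,6R)-5-[2-(benzyloxy)ethyl]-3-[(1S)-1-{[tert-butyl(dimethyl)silyl]oxy}prop-2-en-1-yl]-6-ethenyl-6-methyl-1,4-dioxan-2-one | C=C[C@H](O[Si](C)(C)C(C)(C)C)[C@@H]1O[C@@H](CCOCc2ccccc2)[C@@](C)(C=C)OC1=O | intermediate
15 | 2-chloroethanol | OCCCl | starting material
16 | 2-chloroethyl trifluoromethanesulfonate | ClCCOS(=O)(=O)C(F)(F)F | intermediate
17 | lithium enolate of 14 | C=C[C@H](O[Si](C)(C)C(C)(C)C)C1=C(O[Li])O[C@](C)(C=C)[C@H](CCOCc2ccccc2)O1 | intermediate (not isolated)
18 | (3R,5S,6R)-5-[2-(benzyloxy)ethyl]-3-[(1S)-1-{[tert-butyl(dimethyl)silyl]oxy}prop-2-en-1-yl]-3-(2-chloroethyl)-6-ethenyl-6-methyl-1,4-dioxan-2-one | C=C[C@H](O[Si](C)(C)C(C)(C)C)[C@@]1(CCCl)O[C@@H](CCOCc2ccccc2)[C@@](C)(C=C)OC1=O | intermediate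
19 | (1R,2S,5R,9S)-9-[2-(benzyloxy)ethyl]-2-{[tert-butyl(dimethyl)silyl]oxy}-1-(2-chloroethyl)-5-methyl-6,8-dioxabicyclo[3.2.2]non-3-en-7-one | ClCC[C@@]12O[C@@H](CCOCc3ccccc3)[C@@](C)(C=C[C@@H]1O[Si](C)(C)C(C)(C)C)OC2=O | intermediate
20 | (1R,2S,5R,9S)-2-{[tert-butyl(dimethyl)silyl]oxy}-1-(2-chloroethyl)-9-(2-hydroxyethyl)-5-methyl-6,8-dioxabicyclo[3.2.2]nonan-7-one | ClCC[C@@]12O[C@@H](CCO)[C@@](C)(CC[C@@H]1O[Si](C)(C)C(C)(C)C)OC2=O | intermediate
21 | (1R,2S,5R,9S)-2-{[tert-butyl(dimethyl)silyl]oxy}-1-(2-chloroethyl)-9-(2-iodoethyl)-5-methyl-6,8-dioxabicyclo[3.2.2]nonan-7-one | ClCC[C@@]12O[C@@H](CCI)[C@@](C)(CC[C@@H]1O[Si](C)(C)C(C)(C)C)OC2=O | intermediate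
22 | but-2-yn-1-ol | CC#CCO | starting material
23 | sodium cyclic alkenylaluminate from 22 (aluminium on C3, bound to the C1 oxygen) | CC1=CCO[Al-]1(OCCOC)OCCOC.[Na+] | intermediate (not isolated)
24 | (2Z)-3-iodobut-2-en-1-ol | C/C(I)=C/CO | intermediate
25 | tert-butyl{[(2Z)-3-iodobut-2-en-1-yl]oxy}dimethylsilane | C/C(I)=C/CO[Si](C)(C)C(C)(C)C | intermediate
26 | alkylzinc iodide from 21 (zinc on C16) | ClCC[C@@]12O[C@@H](CC[Zn]I)[C@@](C)(CC[C@@H]1O[Si](C)(C)C(C)(C)C)OC2=O | intermediate (not isolated)
27 | (1R,2S,5R,9S)-2-{[tert-butyl(dimethyl)silyl]oxy}-9-[(3Z)-5-{[tert-butyl(dimethyl)silyl]oxy}-3-methylpent-3-en-1-yl]-1-(2-chloroethyl)-5-methyl-6,8-dioxabicyclo[3.2.2]nonan-7-one | ClCC[C@@]12O[C@@H](CC/C(C)=C\CO[Si](C)(C)C(C)(C)C)[C@@](C)(CC[C@@H]1O[Si](C)(C)C(C)(C)C)OC2=O | intermediate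
28 | (1R,2S,5R,9S)-2-{[tert-butyl(dimethyl)silyl]oxy}-9-[(3Z)-5-{[tert-butyl(dimethyl)silyl]oxy}-3-methylpent-3-en-1-yl]-1-(2-iodoethyl)-5-methyl-6,8-dioxabicyclo[3.2.2]nonan-7-one | ICC[C@@]12O[C@@H](CC/C(C)=C\CO[Si](C)(C)C(C)(C)C)[C@@](C)(CC[C@@H]1O[Si](C)(C)C(C)(C)C)OC2=O | intermediate
29 | prop-2-yn-1-ol | C#CCO | starting material
30 | methylmagnesium bromide | C[Mg]Br | starting material
31 | alkenylmagnesium alkoxide from 29 (magnesium on C3 cis to the CH2O group) | C/C(CO[Mg]Br)=C/[Mg]Br | intermediate (not isolated)
32 | (2Z)-3-iodo-2-methylprop-2-en-1-ol | C/C(CO)=C/I | intermediate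
33 | tert-butyl{[(2Z)-3-iodo-2-methylprop-2-en-1-yl]oxy}dimethylsilane | C/C(CO[Si](C)(C)C(C)(C)C)=C/I | intermediate
34 | alkylzinc iodide from 28 (zinc on C4) | I[Zn]CC[C@@]12O[C@@H](CC/C(C)=C\CO[Si](C)(C)C(C)(C)C)[C@@](C)(CC[C@@H]1O[Si](C)(C)C(C)(C)C)OC2=O | intermediate (not isolated)
35 | (1R,2S,5R,9S)-2-{[tert-butyl(dimethyl)silyl]oxy}-1-[(3Z)-5-{[tert-butyl(dimethyl)silyl]oxy}-4-methylpent-3-en-1-yl]-9-[(3Z)-5-{[tert-butyl(dimethyl)silyl]oxy}-3-methylpent-3-en-1-yl]-5-methyl-6,8-dioxabicyclo[3.2.2]nonan-7-one | C/C(=C/CC[C@@]12O[C@@H](CC/C(C)=C\CO[Si](C)(C)C(C)(C)C)[C@@](C)(CC[C@@H]1O[Si](C)(C)C(C)(C)C)OC2=O)CO[Si](C)(C)C(C)(C)C | intermediate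
36 | (1R,2S,5R,9S)-2-hydroxy-1-[(3Z)-5-hydroxy-4-methylpent-3-en-1-yl]-9-[(3Z)-5-hydroxy-3-methylpent-3-en-1-yl]-5-methyl-6,8-dioxabicyclo[3.2.2]nonan-7-one (CNP0105745.1) | C/C(=C/CC[C@@]12O[C@@H](CC/C(C)=C\CO)[C@@](C)(CC[C@@H]1O)OC2=O)CO | target

## Step count and least certain steps

Total: 20 steps. Longest linear sequence: 15 steps (1–7, 9–12, 15, 16, 19, 20); steps 8, 13–14 and 17–18 make the three side fragments.

**Step 10 (key step).** Loading of the catalyst onto either vinyl group is slow, because one adjoins a fully substituted carbon and the other a silyloxy-bearing carbon next to one. The closure also needs the ring-A boat with both arms in flagpole positions, which is sparsely populated. Intermolecular metathesis, catalyst decay and ruthenium-hydride isomerisation of the allylic silyl ether can therefore outrun ring closure. Fallback, from 18 back to 19: the lactone is opened first so that the metathesis becomes a simple monocyclic seven-membered closure assisted by a free tertiary allylic hydroxyl. Methanolysis of 18 (NaOMe cat., MeOH, 0 °C) should give the seco methyl ester, methyl (2R,3S)-2-{[(3S,4R)-1-(benzyloxy)-4-hydroxy-4-methylhex-5-en-3-yl]oxy}-3-{[tert-butyl(dimethyl)silyl]oxy}-2-(2-chloroethyl)pent-4-enoate F1. The same catalyst, RuCl2(=CHPh)(PCy3)(H2IMes) in CH2Cl2 at 40 °C, closes it to the oxepene, methyl (2R,3S,6R,7S)-7-[2-(benzyloxy)ethyl]-3-{[tert-butyl(dimethyl)silyl]oxy}-2-(2-chloroethyl)-6-hydroxy-6-methyl-2,3,6,7-tetrahydrooxepine-2-carboxylate F2. Transesterification of the C9 alkoxide onto the ester (NaH cat., toluene, 60 °C, 4 Å MS to take up methanol) then closes the lactone bridge and gives 19.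

**Step 6.** C12 is the one stereocentre not fixed by a ring. A competing boat transition state or attack on the other enolate face would erode it, and the aldolate can revert during work-up. Fallback, from 10 back to 18, replaces transition-state control by reagent control after the quaternary centre is in place:
- the aldol is run as a plain lithium aldol (LiN(iPr)2, 11, THF, −78 °C) and the adduct is taken on as the carbinol mixture, (5S,6R)-5-[2-(benzyloxy)ethyl]-6-ethenyl-3-(1-hydroxyprop-2-en-1-yl)-6-methyl-1,4-dioxan-2-one F3;
- the conditions of step 7 give the silyl ethers F4 and those of step 9 the alkylated lactones F5 (C6 set by the template, carbinol carbon mixed);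
- HF·pyridine frees the alcohols F6, and Dess–Martin periodinane converges both epimers on the vinyl ketone, (3R,5S,6R)-5-[2-(benzyloxy)ethyl]-3-(2-chloroethyl)-6-ethenyl-6-methyl-3-(prop-2-enoyl)-1,4-dioxan-2-one F7;
- Corey–Bakshi–Shibata reduction with (R)-1-methyl-3,3-diphenyltetrahydro-1H,3H-pyrrolo[1,2-c][1,3,2]oxazaborole and catecholborane (toluene, −78 °C; fully substituted C6 as the large group, vinyl as the small one) should give the (1S)-alcohol, (3R,5S,6R)-5-[2-(benzyloxy)ethyl]-3-(2-chloroethyl)-6-ethenyl-3-[(1S)-1-hydroxyprop-2-en-1-yl]-6-methyl-1,4-dioxan-2-one F8;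
- the conditions of step 7 convert F8 into 18.

**Step 9.** Removal of the hindered tertiary C6–H may be slow. Once formed, the enolate can expel silanolate to a dienyl lactone, or ring-contract by [3,3] rearrangement if it has to be warmed before the triflate is consumed. Fallback, from 13 back to 18, is a Fráter–Seebach-type dianion alkylation in which the β-oxygen is an alkoxide and cannot leave. Alcohol 13 with LiN(iPr)2 (2.2 equiv, THF, −78 °C) gives the dilithium alkoxide–enolate F9. The chelated alkoxide holds the vinyl group on the face away from the incoming electrophile, which matches the ring bias. Triflate 16 (1.05 equiv) then alkylates at carbon to give the alcohol F8 described under step 6, and the conditions of step 7 give 18.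

**Step 3.** Ylide attack at a CH2 flanked by a fully substituted carbon is slow, while the ylide decomposes above 0 °C; the neighbouring alkoxide can also migrate the epoxide (Payne rearrangement) and stall the reaction. Fallback, from 4 back to 7, splits the homologation into a robust carbanion opening and a separate elimination. (Phenylsulfanyl)methyllithium (thioanisole, n-BuLi, DABCO, THF, 0 °C) opens the epoxide at C10 to the sulfide, (3R,4S)-6-(benzyloxy)-3-methyl-1-(phenylsulfanyl)hexane-3,4-diol F10. NaIO4 (MeOH–H2O) gives the sulfoxide, (3R,4S)-6-(benzyloxy)-3-methyl-1-(phenylsulfinyl)hexane-3,4-diol F11. Thermal syn-elimination (toluene, CaCO3, 110 °C) gives 7.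

**Step 19.** Iodide 28 sits γ to the lactone carbonyl. During a slow zinc insertion, zinc iodide can promote carbonyl-oxygen participation with loss of the tertiary C9–O bond (interchange to a spiro γ-butyrolactone), and the organozinc can be protonated before it couples. Fallback, from 28 and 33 directly to 35, avoids any standing organometallic: a nickel-catalysed reductive cross-electrophile coupling (NiBr2(MeOCH2CH2OMe), 4,4′-di-tert-butyl-2,2′-bipyridine, Mn powder, DMA, 23 °C) joins the alkyl iodide and the vinyl iodide in one pot. It makes no compound outside the route.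

## Further compounds

F1 | step 10 | methyl (2R,3S)-2-{[(3S,4R)-1-(benzyloxy)-4-hydroxy-4-methylhex-5-en-3-yl]oxy}-3-{[tert-butyl(dimethyl)silyl]oxy}-2-(2-chloroethyl)pent-4-enoate | COC(=O)[C@](CCCl)(O[C@@H](CCOCc1ccccc1)[C@](C)(O)C=C)[C@@H](O[Si](C)(C)C(C)(C)C)C=C
F2 | step 10 | methyl (2R,3S,6R,7S)-7-[2-(benzyloxy)ethyl]-3-{[tert-butyl(dimethyl)silyl]oxy}-2-(2-chloroethyl)-6-hydroxy-6-methyl-2,3,6,7-tetrahydrooxepine-2-carboxylate | COC(=O)[C@]1(CCCl)O[C@@H](CCOCc2ccccc2)[C@](C)(O)C=C[C@@H]1O[Si](C)(C)C(C)(C)C
F3 | step 6 | (5S,6R)-5-[2-(benzyloxy)ethyl]-6-ethenyl-3-(1-hydroxyprop-2-en-1-yl)-6-methyl-1,4-dioxan-2-one, mixture at C3 and the carbinol carbon | C=CC(O)C1O[C@@H](CCOCc2ccccc2)[C@@](C)(C=C)OC1=O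
F4 | step 6 | tert-butyldimethylsilyl ether of F3, mixture at C3 and the carbinol carbon | C=CC(O[Si](C)(C)C(C)(C)C)C1O[C@@H](CCOCc2ccccc2)[C@@](C)(C=C)OC1=O
F5 | step 6 | (3R,5S,6R)-5-[2-(benzyloxy)ethyl]-3-(1-{[tert-butyl(dimethyl)silyl]oxy}prop-2-en-1-yl)-3-(2-chloroethyl)-6-ethenyl-6-methyl-1,4-dioxan-2-one, mixture at the carbinol carbon | C=CC(O[Si](C)(C)C(C)(C)C)[C@@]1(CCCl)O[C@@H](CCOCc2ccccc2)[C@@](C)(C=C)OC1=O
F6 | step 6 | (3R,5S,6R)-5-[2-(benzyloxy)ethyl]-3-(2-chloroethyl)-6-ethenyl-3-(1-hydroxyprop-2-en-1-yl)-6-methyl-1,4-dioxan-2-one, mixture at the carbinol carbon | C=CC(O)[C@@]1(CCCl)O[C@@H](CCOCc2ccccc2)[C@@](C)(C=C)OC1=O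
F7 | step 6 | (3R,5S,6R)-5-[2-(benzyloxy)ethyl]-3-(2-chloroethyl)-6-ethenyl-6-methyl-3-(prop-2-enoyl)-1,4-dioxan-2-one | C=CC(=O)[C@@]1(CCCl)O[C@@H](CCOCc2ccccc2)[C@@](C)(C=C)OC1=O
F8 | step 6 | (3R,5S,6R)-5-[2-(benzyloxy)ethyl]-3-(2-chloroethyl)-6-ethenyl-3-[(1S)-1-hydroxyprop-2-en-1-yl]-6-methyl-1,4-dioxan-2-one | C=C[C@H](O)[C@@]1(CCCl)O[C@@H](CCOCc2ccccc2)[C@@](C)(C=C)OC1=O
F9 | step 9 | dilithium alkoxide–enolate of 13 | C=C[C@H](O[Li])C1=C(O[Li])O[C@](C)(C=C)[C@H](CCOCc2ccccc2)O1
F10 | step 3 | (3R,4S)-6-(benzyloxy)-3-methyl-1-(phenylsulfanyl)hexane-3,4-diol | O[C@](C)(CCSc1ccccc1)[C@@H](O)CCOCc1ccccc1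
F11 | step 3 | (3R,4S)-6-(benzyloxy)-3-methyl-1-(phenylsulfinyl)hexane-3,4-diol, mixture at sulfur | O[C@](C)(CCS(=O)c1ccccc1)[C@@H](O)CCOCc1ccccc1
F0 | step 19 | none | none
A1 | alternative 1 | tris(tert-butyldimethylsilyl) oxepane-2-carboxylic acid with exocyclic C9 methylene and both side chains | C/C(=C/CC[C@@]1(C(=O)O)O[C@@H](CC/C(C)=C\CO[Si](C)(C)C(C)(C)C)C(=C)CC[C@@H]1O[Si](C)(C)C(C)(C)C)CO[Si](C)(C)C(C)(C)C
A2 | alternative 1 | bicyclic iodomethyl lactone (CH2I in place of the C9 methyl), tris(tert-butyldimethylsilyl) ether | C/C(=C/CC[C@@]12O[C@@H](CC/C(C)=C\CO[Si](C)(C)C(C)(C)C)[C@@](CI)(CC[C@@H]1O[Si](C)(C)C(C)(C)C)OC2=O)CO[Si](C)(C)C(C)(C)C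
A3 | alternative 2 | open-chain C8 ketone with free C6 and C12 hydroxyls, C9 triethylsilyl ether and C14 as 4-methoxybenzyl ether | C/C(=C/CC[C@](O)(COCc1ccc(OC)cc1)[C@@H](O)CC[C@@](C)(O[Si](CC)(CC)CC)C(=O)CC/C(C)=C\CO[Si](C)(C)C(C)(C)C)CO[Si](C)(C)C(C)(C)C
A4 | alternative 2 | bicyclic ketal at C8 (bonded to O7 and to the C12 oxygen) | C/C(=C/CC[C@@]1(COCc2ccc(OC)cc2)O[C@@]3(CC/C(C)=C\CO[Si](C)(C)C(C)(C)C)[C@@](C)(CC[C@@H]1O3)O[Si](CC)(CC)CC)CO[Si](C)(C)C(C)(C)C
A5 | alternative 2 | oxepane with C8–H set and free C12 hydroxyl | C/C(=C/CC[C@@]1(COCc2ccc(OC)cc2)O[C@@H](CC/C(C)=C\CO[Si](C)(C)C(C)(C)C)[C@@](C)(CC[C@@H]1O)O[Si](CC)(CC)CC)CO[Si](C)(C)C(C)(C)C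
A6 | alternative 3 | 3-bromo-1,4-dioxan-2-one with the C10–C12 aldehyde tether on C9 and both side chains, either configuration at C6 | C/C(=C/CCC1(Br)O[C@@H](CC/C(C)=C\CO[Si](C)(C)C(C)(C)C)[C@@](C)(CCC=O)OC1=O)CO[Si](C)(C)C(C)(C)C
A7 | alternative 3 | bis(tert-butyldimethylsilyl) ether of the target | C/C(=C/CC[C@@]12O[C@@H](CC/C(C)=C\CO[Si](C)(C)C(C)(C)C)[C@@](C)(CC[C@@H]1O)OC2=O)CO[Si](C)(C)C(C)(C)C
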